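## The problem

Bisnorstriatol 17 is made of two identical 5-alkylresorcinol rings whose C5 carbons are joined by an unbranched chain of fourteen methylene groups. The molecule is achiral and has no stereocenter, so nothing has to be set and no center can steer another; what has to be solved is regiochemistry and chain length. In each ring the chain stands meta to both hydroxyl groups, which is the one position that electrophilic substitution of resorcinol or its ethers does not reach, because both oxygens direct to C2, C4 and C6. The rings must therefore either be bought with the 1,3,5-pattern in place and joined to the chain, or be built in such a way that the pattern follows from the ring closure. Exactly fourteen carbons must lie between the rings, and since homologues differing by one or two CH2 groups would be almost inseparable from so waxy a compound, the chain is best taken intact from one defined building block. The free resorcinol units are electron-rich, are oxidised easily in base and react with electrophiles at carbon as well as at oxygen, so part of the oxygenation should stay masked until the last step, and the twofold symmetry invites doing every operation on both ends at once. The feature that opens the key step is that the six carbons of each ring map onto a 3-alkylcyclobut-2-en-1-one and an alkoxyacetylene: the carbonyl carbon becomes C1 (C–OH), the cyclobutenone carbons C2, C3 and C4 become C4 (CH), C5 (chain-bearing) and C6 (CH), and the two alkyne carbons become C2 (the CH between the oxygens) and C3 (C–OMe).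

## Retrosynthesis

**From 17 back to 16.** The two O–CH3 bonds of 5,5'-(tetradecane-1,14-diyl)bis(3-methoxyphenol) 16 are cut last. A methyl ether is chosen because the ring-forming step delivers one free hydroxyl and one ether per ring, and because a methoxyalkyne, unlike an ethoxyalkyne, has no β-hydrogen and cannot lose an alkene on heating. Compound 16 is hardly simpler than 17, but it is exactly what the ring construction gives. The forward reaction only has to cleave two aryl methyl ethers on a molecule with no other functional group.

**From 16 back to 8 and 11 (key disconnection).** In each ring the bonds C1–C2 and C3–C4 (phenol numbering) are cut, which removes C2 and C3 as one molecule of methoxyacetylene 11 per ring and leaves 3,3'-(tetradecane-1,14-diyl)bis(cyclobut-2-en-1-one) 8. The neighbouring cuts, at the aryl–CH2 bonds or inside the chain, would need a pre-formed 3,5-dioxygenated arene and would still have to join it to the chain. Here the 1,3,5-pattern follows from the mechanism, and neither precursor contains an aromatic ring or a pre-set oxygenation pattern. Two benzene rings and four skeletal bonds arise in one operation from a C22 diketone and two molecules of a C3 ynol ether. The forward reaction asks for three things: both ends must react, the ketene–alkyne cycloaddition must be regioselective, and the ketene intermediates must be trapped by the alkyne and not by the phenol that is forming.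

**From 8 back to 7, and from 7 to 4 and 5.** The CH2 group of each cyclobutenone is first traced back to a CCl2 group, giving 3,3'-(tetradecane-1,14-diyl)bis(4,4-dichlorocyclobut-2-en-1-one) 7. Cutting the ring bonds C1–C2 and C3–C4 of each four-membered ring then leads to octadeca-1,17-diyne 4 and two molecules of dichloroketene 6, made in the flask from trichloroacetyl chloride 5. Ketene itself does not add to unactivated alkynes; dichloroketene does, and its chlorine atoms are removed afterwards with zinc. The precursor is an unfunctionalised diyne. The forward cycloaddition must join the ketene carbonyl carbon to the terminal alkyne carbon so that the chain sits at C3, and it must do so at both ends.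

**From 4 back to 2 and 3.** The C2–C3 and C16–C17 bonds of the diyne are cut, giving 1,14-dibromotetradecane 2 and two molecules of lithium acetylide–ethylenediamine complex 3. This keeps the fourteen methylene groups in one piece, and each ethynyl group supplies exactly the two carbons that become C2 and C3 of a cyclobutenone, so that the eighteen carbons of 4 are the fourteen of 2 plus two from each acetylide. The forward reaction is a twofold SN2 alkylation at primary carbon.

**From 2 back to 1.** The two C–Br bonds are traced back to the C–OH bonds of commercial tetradecane-1,14-diol 1, which fixes the chain length from the outset.

**From 11 back to 9.** Methoxyacetylene 11 is volatile and is not a stock chemical. It is traced back, through sodium methoxyacetylide 10, to commercial chloroacetaldehyde dimethyl acetal 9 by loss of methanol and hydrogen chloride.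

## Roads not taken

Alternative 1: Reductive alkylation of a benzoic acid at both chain ends, followed by decarboxylative rearomatization.
- **Cut:** the two ring-carbon to chain-carbon bonds.
- **Forward key step:** two molecules of 3,5-dimethoxybenzoic acid A1 would be reduced with lithium in liquid ammonia. The two ends of dibromide 2 would then alkylate the resulting dianions at C1 to give the bis(dihydrobenzoic acid) A2. Oxidative decarboxylation, for example with lead tetraacetate Pb(OAc)4, would restore both benzene rings, and the four methyl ethers would then be cleaved.
- **Merits:** the carboxyl group marks the chain position, so the 1,3,5-pattern is automatic. The whole carbon skeleton stands after one operation on two cheap compounds.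
- **Weak points:** dibromide 2 is almost insoluble in liquid ammonia, so the second alkylation would be heterogeneous and would compete with elimination and aminolysis. A2 carries four acid-labile enol ethers. The rings are reduced only to be reoxidised with a stoichiometric oxidant, and four ethers instead of two must be cleaved.
- **Comparison:** this road is clearly shorter, about four steps against seven, and that has to be conceded. The chosen plan sets against it homogeneous reactions in ordinary solvents, no redox detour through a dearomatised ring, and a penultimate compound 16 in which the two oxygens of each ring are already differentiated.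

Alternative 2: A cyclic C8 alkene inserted into a shorter diaryl alkene by ring-opening insertion metathesis.
- **Cut:** the C3–C4 and C11–C12 bonds of the chain, after two double bonds have been introduced retrosynthetically.
- **Forward key step:** (E)-1,6-bis(3,5-dimethoxyphenyl)hex-3-ene A3, used in excess, would be treated with cis-cyclooctene A4 and the second-generation Grubbs catalyst RuCl2(=CHPh)(PCy3)(H2IMes). Opening of one ring and insertion of its eight carbons between the two halves of A3 would give the diene A5. Hydrogenation and ether cleavage would finish the synthesis.
- **Merits:** the step is catalytic, neutral and tolerant of aryl ethers. Alkene geometry does not matter because hydrogenation follows.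
- **Weak points:** insertion of exactly one C8 unit is a statistical event, and ring-opening oligomerisation gives chains with two or three such units. Alkene migration by ruthenium hydride species can shift a double bond before a later metathesis event, which yields homologues one CH2 shorter or longer; after hydrogenation these would be nearly impossible to remove. A3 is not commercial, needs its own steps, and must be used in excess and recycled.
- **Comparison:** in step count and catalyst economy this road is about equal to or slightly better than the chosen plan. The chosen plan offers fidelity of chain length: the fourteen methylenes come from the single compound 1, and the key step forms only ring bonds.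

Alternative 3: Biomimetic aldol aromatization of a polyketide-like chain at both ends.
- **Cut:** in each ring, the bond between the chain-bearing carbon and the neighbouring ring carbon that carries an ester.
- **Forward key step:** the hexaketo diester A6 would be exposed to buffer or hydroxide. At each terminus the C2 methylene would attack the ketone five carbons further along the chain in an intramolecular aldol reaction. Dehydration and enolisation would give the bis(2,4-dihydroxybenzoate) A7, and saponification and decarboxylation would then give 17.
- **Merits:** it follows the biosynthesis and is short on paper. Both oxygens of each ring arrive as free phenols, so no ether cleavage is needed, and the chain position is fixed by the aldol connectivity.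
- **Weak points:** A6 would have to be made by acylating two polyanions of methyl 3,5-dioxohexanoate A8 with dimethyl hexadecanedioate A9, which is demanding polyanion chemistry at both ends of a poorly soluble chain. A6 exists as a mixture of enol forms and can also close by Claisen condensation to an acylphloroglucinol or by lactonisation to a 4-hydroxy-2-pyrone. Each end must choose the aldol mode, and the choice depends on pH.
- **Comparison:** in protecting-group economy this road is better than the chosen plan. The chosen plan sets against it a stable, characterisable precursor 8 and a ring closure with a single regiochemical decision that is fixed by the polarisation of the alkyne.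

Key step: step 6

## Route

Remark: the two chain ends are taken to react independently, so each twofold step consumes two molecules of its partner per molecule of chain compound (the second one is entered under the reagents that add atoms), and the intermediates of step 6 are numbered in their twofold form 12 to 15 although species that are further along at one end than at the other will also be present.

Step 1
Reactants: 1 tetradecane-1,14-diol
Product: 2 1,14-dibromotetradecane
Conditions: CBr4 (2.4 equiv.), PPh3 (2.4 equiv.), CH2Cl2–THF, 0 °C → rt
Reagents that add atoms: carbon tetrabromide, BrC(Br)(Br)Br
Why: Appel reaction; each primary hydroxyl is activated as an alkoxyphosphonium ion and displaced by bromide in an SN2 step, and the diol has no other functional group that could interfere.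

Step 2
Reactants: 2 1,14-dibromotetradecane; 3 lithium acetylide–ethylenediamine complex (two equivalents react)
Product: 4 octadeca-1,17-diyne
Conditions: LiC≡CH·H2NCH2CH2NH2 (3 equiv.), DMSO–THF, 10 °C → rt
Reagents that add atoms: second equivalent of lithium acetylide–ethylenediamine complex 3, [Li]C#C.NCCN
Why: Twofold SN2 alkylation of an acetylide by a primary alkyl bromide in a dipolar aprotic solvent, one C2 unit per chain end, which gives HC≡C–(CH2)14–C≡CH with eighteen carbons. Keeping the mixture at or below room temperature should limit E2 elimination and base-induced migration of the terminal triple bonds.

Step 3
Reactants: 4 octadeca-1,17-diyne; 5 trichloroacetyl chloride (two equivalents react)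
Product: 7 3,3'-(tetradecane-1,14-diyl)bis(4,4-dichlorocyclobut-2-en-1-one), via dichloroketene 6 (not isolated)
Conditions: Cl3CCOCl (4 equiv., slow addition), Zn–Cu couple, Et2O–DME, rt
Reagents that add atoms: second equivalent of trichloroacetyl chloride 5, ClC(=O)C(Cl)(Cl)Cl
Why: Zinc dechlorinates 5 to dichloroketene 6, and one molecule of 6 adds to each terminal alkyne in a ketene–alkyne [2+2] cycloaddition. The electrophilic ketene carbonyl carbon bonds to the terminal alkyne carbon, so the chain should end at C3 next to the CCl2 group, and DME ties up the ZnCl2 that would otherwise degrade the product.

Step 4
Reactants: 7 3,3'-(tetradecane-1,14-diyl)bis(4,4-dichlorocyclobut-2-en-1-one)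
Product: 8 3,3'-(tetradecane-1,14-diyl)bis(cyclobut-2-en-1-one)
Conditions: Zn dust, AcOH, TMEDA, EtOH, 0 °C → rt
Reagents that add atoms: none
Why: Reductive dechlorination of an α,α-dichloro ketone through zinc enolates that are protonated by acetic acid; the TMEDA–acetic acid buffer should keep the zinc salts from opening the strained enone, as it does for simple 3-alkyl-4,4-dichlorocyclobutenones.

Step 5
Reactants: 9 chloroacetaldehyde dimethyl acetal
Product: 11 methoxyacetylene, via sodium methoxyacetylide 10 (not isolated)
Conditions: NaNH2 (3 equiv.), liq. NH3, −33 °C; evaporate NH3; sat. aq. NaCl, −20 °C → rt; distil through CaCl2 into toluene at −78 °C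
Reagents that add atoms: none
Why: Twofold base-induced β-elimination, first of methanol and then of hydrogen chloride, with the third equivalent of amide storing the ynol ether as its acetylide 10. Aqueous quenching should release 11, which boils near room temperature and is collected as a cold, dry toluene solution and used at once.

Step 6
Reactants: 8 3,3'-(tetradecane-1,14-diyl)bis(cyclobut-2-en-1-one); 11 methoxyacetylene (two equivalents react)
Product: 16 5,5'-(tetradecane-1,14-diyl)bis(3-methoxyphenol), via bis(vinylketene) 12 (not isolated), via bis(vinylcyclobutenone) 13 (not isolated), via bis(dienylketene) 14 (not isolated), via bis(cyclohexadienone) 15 (not isolated)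
Conditions: methoxyacetylene (6 equiv.), toluene, 80 °C, sealed tube
Reagents that add atoms: second equivalent of methoxyacetylene 11, C#COC
Why: Danheiser benzannulation, run at both ends of 8 with one molecule of 11 per ring. At 80 °C each cyclobutenone should open reversibly in a four-electron electrocyclic reaction to a vinylketene (12), whose ketene C=C bond adds methoxyacetylene in a [2+2] cycloaddition to give the 3-methoxy-4-vinylcyclobutenone units of 13. A second four-electron opening gives the dienylketene 14, and each benzene ring is then closed by a six-electron disrotatory electrocyclization that joins the ketene carbon to the terminal methylidene carbon; the cyclohexadienone 15 so formed tautomerizes to the phenol, which makes the cascade irreversible. The closest known reaction is the benzannulation of simple 3-alkylcyclobutenones with alkoxyalkynes to 5-alkylresorcinol monoethers, used here twice on a substrate whose ends are fourteen methylenes apart and cannot interact. No stereocenter survives: the sp3 ring carbons of 13 are transient, and because the opening of 13 is reversible only the dienylketene geometry drawn for 14, with ketene and vinyl cis, is drained off by ring closure. The selectivity the step needs is the regiochemistry of the [2+2] step, and the polarization of the ynol ether secures it, since the oxygen lone pair makes the unsubstituted alkyne carbon the nucleophile that bonds to the electrophilic ketene carbonyl carbon, which places the methoxy group meta to the new hydroxyl and the chain meta to both. An excess of 11 in a closed vessel should keep the alkyne, not the product phenol, the main trap for the ketenes, and a treatment with K2CO3 in methanol during work-up would return any phenol that was acylated.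

Step 7
Reactants: 16 5,5'-(tetradecane-1,14-diyl)bis(3-methoxyphenol)
Product: 17 bisnorstriatol
Conditions: BBr3 (6 equiv.), CH2Cl2, −78 °C → rt; then H2O, 0 °C
Reagents that add atoms: none
Why: Lewis acid cleavage of aryl methyl ethers; boron coordinates the ether oxygen, bromide attacks the methyl group in an SN2 step, and water hydrolyses the aryl borates, while the saturated chain and the rings are inert to the reagent.

## Compound list

1 | tetradecane-1,14-diol | OCCCCCCCCCCCCCCO | starting material
2 | 1,14-dibromotetradecane | BrCCCCCCCCCCCCCCBr | intermediate
3 | lithium acetylide–ethylenediamine complex | [Li]C#C.NCCN | starting material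
4 | octadeca-1,17-diyne | C#CCCCCCCCCCCCCCCC#C | intermediate
5 | trichloroacetyl chloride | ClC(=O)C(Cl)(Cl)Cl | starting material
6 | dichloroketene | O=C=C(Cl)Cl | intermediate
7 | 3,3'-(tetradecane-1,14-diyl)bis(4,4-dichlorocyclobut-2-en-1-one) | O=C1C=C(CCCCCCCCCCCCCCC2=CC(=O)C2(Cl)Cl)C1(Cl)Cl | intermediate
8 | 3,3'-(tetradecane-1,14-diyl)bis(cyclobut-2-en-1-one) | O=C1C=C(CCCCCCCCCCCCCCC2=CC(=O)C2)C1 | intermediate
9 | chloroacetaldehyde dimethyl acetal (2-chloro-1,1-dimethoxyethane) | COC(CCl)OC | starting material
10 | sodium methoxyacetylide | [Na+].[C-]#COC | intermediate
11 | methoxyacetylene (methoxyethyne) | C#COC | intermediate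
12 | 3,18-dimethylideneicosa-1,19-diene-1,20-dione, the bis(vinylketene) | O=C=CC(=C)CCCCCCCCCCCCCCC(=C)C=C=O | intermediate
13 | 4,4'-(octadeca-1,17-diene-2,17-diyl)bis(3-methoxycyclobut-2-en-1-one), the bis(vinylcyclobutenone), mixture of stereoisomers at the two sp3 ring carbons | O=C1C=C(OC)C1C(=C)CCCCCCCCCCCCCCC(=C)C1C(OC)=CC1=O | intermediate
14 | (3E,21E)-3,22-dimethoxy-5,20-dimethylidenetetracosa-1,3,21,23-tetraene-1,24-dione, the bis(dienylketene) | O=C=C/C(OC)=C\C(=C)CCCCCCCCCCCCCCC(=C)/C=C(OC)\C=C=O | intermediate
15 | 5,5'-(tetradecane-1,14-diyl)bis(3-methoxycyclohexa-2,4-dien-1-one), the bis(cyclohexadienone) | O=C1C=C(OC)C=C(CCCCCCCCCCCCCCC2=CC(OC)=CC(=O)C2)C1 | intermediate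
16 | 5,5'-(tetradecane-1,14-diyl)bis(3-methoxyphenol) | COc1cc(O)cc(CCCCCCCCCCCCCCc2cc(O)cc(OC)c2)c1 | intermediate
17 | bisnorstriatol, 5,5'-(tetradecane-1,14-diyl)bis(benzene-1,3-diol) | Oc1cc(O)cc(CCCCCCCCCCCCCCc2cc(O)cc(O)c2)c1 | target

## Step count and least certain steps

Total step count: 7. Longest linear sequence: 6 steps (steps 1, 2, 3, 4, 6 and 7); step 5 is a one-step side branch that supplies the alkyne.

**Risk 1, step 6 (key step).** The most likely failure is interception of the ketene intermediates by something other than the alkyne. The hydroxyl of an end that has already become a phenol can be acylated by a vinylketene of another molecule. Because every molecule carries two reacting ends, this would build ester-linked oligomers, not a simple by-product. If the volatile alkyne escapes into the head space, ketene dimerisation would gain ground, and one end could stall at the mono-annulated stage. The fallback gives up ring construction and sets out from dibromide 2. 3,5-Dimethoxyphenylmagnesium bromide F1, made from commercial 1-bromo-3,5-dimethoxybenzene and magnesium in THF, would be coupled at both ends of 2 with catalytic Li2CuCl4 in THF–NMP to give 1,14-bis(3,5-dimethoxyphenyl)tetradecane F2. BBr3 in CH2Cl2 would then cleave all four ethers, and the route is rejoined at the target 17.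

**Risk 2, step 3.** The most likely failure is incomplete cycloaddition at the second alkyne, together with Lewis-acid damage: the ZnCl2 formed alongside dichloroketene promotes polymerisation of the ketene and ring opening of the dichlorocyclobutenone, and a lipophilic diyne in a heterogeneous mixture reacts slowly. The fallback avoids any cycloaddition on the long chain and sets out from 2. Magnesium in THF would convert it into tetradecane-1,14-diylbis(magnesium bromide) F3, which would add in 1,2-fashion to two equivalents of commercial 3-ethoxycyclobut-2-en-1-one to give 1,1'-(tetradecane-1,14-diyl)bis(3-ethoxycyclobut-2-en-1-ol) F4. Dilute HCl would hydrolyse the enol ethers with allylic transposition (a Stork–Danheiser sequence on a four-membered vinylogous ester) and return the route at 8, replacing steps 2 to 4.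

**Risk 3, step 4.** The most likely failure is incomplete removal of the second chlorine at one end or, if the reaction is pushed, opening of the strained enone by ethanol under the influence of zinc salts and reduction of the ring double bond. The fallback never introduces chlorine and sets out from diyne 4. N,N-Dimethylketeniminium trifluoromethanesulfonate F5, generated from N,N-dimethylacetamide, Tf2O and 2,4,6-collidine in 1,2-dichloroethane, would add to each alkyne in a [2+2] cycloaddition to give 3,3'-(tetradecane-1,14-diyl)bis(N,N-dimethylcyclobut-2-en-1-iminium) bis(trifluoromethanesulfonate) F6. Hydrolysis with aqueous NaHCO3 would deliver 8 directly.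

**Risk 4, step 5.** The most likely failure is loss of the reagent through volatility and polymerisation during isolation, or carry-over of ammonia, methanol or water, each of which would add to the ketenes of step 6 and consume them. The fallback replaces the prepared alkyne by a purchased one and sets out from 8. Commercial ethoxyacetylene, sold as a solution in hexanes, would be used in the benzannulation at 80 °C to give 5,5'-(tetradecane-1,14-diyl)bis(3-ethoxyphenol) F7. The temperature must be held there because 1-ethoxyalkynes lose ethene by a retro-ene reaction at higher temperature. BBr3 would then cleave the ethyl ethers and rejoin the route at 17.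

## Further compounds

F1 | step 6 | 3,5-dimethoxyphenylmagnesium bromide | COc1cc(OC)cc([Mg]Br)c1
F2 | step 6 | 1,14-bis(3,5-dimethoxyphenyl)tetradecane | COc1cc(OC)cc(CCCCCCCCCCCCCCc2cc(OC)cc(OC)c2)c1
F3 | step 3 | tetradecane-1,14-diylbis(magnesium bromide) | Br[Mg]CCCCCCCCCCCCCC[Mg]Br
F4 | step 3 | 1,1'-(tetradecane-1,14-diyl)bis(3-ethoxycyclobut-2-en-1-ol), mixture of stereoisomers | CCOC1=CC(O)(CCCCCCCCCCCCCCC2(O)C=C(OCC)C2)C1
F5 | step 4 | N,N-dimethylketeniminium trifluoromethanesulfonate | C=C=[N+](C)C.[O-]S(=O)(=O)C(F)(F)F
F6 | step 4 | 3,3'-(tetradecane-1,14-diyl)bis(N,N-dimethylcyclobut-2-en-1-iminium) bis(trifluoromethanesulfonate) | C[N+](C)=C1C=C(CCCCCCCCCCCCCCC2=CC(=[N+](C)C)C2)C1.[O-]S(=O)(=O)C(F)(F)F.[O-]S(=O)(=O)C(F)(F)F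
F7 | step 5 | 5,5'-(tetradecane-1,14-diyl)bis(3-ethoxyphenol) | CCOc1cc(O)cc(CCCCCCCCCCCCCCc2cc(O)cc(OCC)c2)c1
A1 | alternative 1 | 3,5-dimethoxybenzoic acid | COc1cc(OC)cc(C(=O)O)c1
A2 | alternative 1 | 1,1'-(tetradecane-1,14-diyl)bis(3,5-dimethoxycyclohexa-2,5-diene-1-carboxylic acid) | COC1=CC(CCCCCCCCCCCCCCC2(C(=O)O)C=C(OC)CC(OC)=C2)(C(=O)O)C=C(OC)C1
A3 | alternative 2 | (E)-1,6-bis(3,5-dimethoxyphenyl)hex-3-ene | COc1cc(CC/C=C/CCc2cc(OC)cc(OC)c2)cc(OC)c1
A4 | alternative 2 | cis-cyclooctene | C1CCC/C=C\CC1
A5 | alternative 2 | (3E,11E)-1,14-bis(3,5-dimethoxyphenyl)tetradeca-3,11-diene | COc1cc(CC/C=C/CCCCCC/C=C/CCc2cc(OC)cc(OC)c2)cc(OC)c1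
A6 | alternative 3 | dimethyl 3,5,7,22,24,26-hexaoxooctacosanedioate | COC(=O)CC(=O)CC(=O)CC(=O)CCCCCCCCCCCCCCC(=O)CC(=O)CC(=O)CC(=O)OC
A7 | alternative 3 | dimethyl 6,6'-(tetradecane-1,14-diyl)bis(2,4-dihydroxybenzoate) | COC(=O)c1c(O)cc(O)cc1CCCCCCCCCCCCCCc1cc(O)cc(O)c1C(=O)OC
A8 | alternative 3 | methyl 3,5-dioxohexanoate | COC(=O)CC(=O)CC(C)=O
A9 | alternative 3 | dimethyl hexadecanedioate | COC(=O)CCCCCCCCCCCCCCC(=O)OC
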